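The dusk flask at 5 °C stands flat from its first reading at 12.0 min, while the dawn run at −10 °C, colder, is still climbing at its last reading, and that contrast is what you have to explain.

the same everywhere: free enzyme 0.05 mol%

|  | substrate | temperature | remark | time |
|---|---|---|---|---|
| dusk | 0.10 M | 5 °C | the very flask that is asked about, followed so far |  |
| dawn | 0.067 M | −10 °C | run made earlier |  |
| flask | 0.10 M | 5 °C |  | 1.5 h |

| run | time / min | target / % | substrate / % |
|---|---|---|---|
| dusk | 12.0 | 43 | 55 |
| dusk | 25.0 | 41 | 54 |
| dusk | 40.0 | 43 | 56 |
| dusk | 50.0 | 44 | 52 |
| dusk | 60.0 | 40 | 54 |
| dusk | 80.0 | 42 | 54 |
| dusk | 90.0 | 42 | 53 |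
| dawn | 0.333 | 3 | 98 |
| dawn | 0.667 | 3 | 95 |
| dawn | 1.00 | 5 | 96 |
| dawn | 2.00 | 11 | 87 |
| dawn | 3.00 | 16 | 83 |
| dawn | 4.00 | 24 | 74 |

(scatter of a reading: 1.5 percentage points)

- target that was removed still counts
- additions bring no volume worth counting

- south-east: at 1.5 h add free enzyme, 100% of the amount charged, then wait 25 min
- south-west: at 1.5 h raise the temperature by 20 K, then wait 25 min
- north: change nothing and wait 25 min more
- north-west: at 1.5 h take out 90% of the target then present, then wait 25 min

* target, in percent of the substrate first charged, at 1.5 h
* the option that brings most further target ("none" if no option brings more than 2 percentage points) (south-east / south-west / north / north-west / none)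
* target present, with what was taken out counted in, in percent of the substrate first charged, after south-west
* target present, with what was taken out counted in, in percent of the substrate first charged, after north-west

Take the two extremes you can solve in your head. In the first, free enzyme lives on and the plateau is a balance between substrate and target, so a second charge brings nothing, while taking target out sets the flask moving again. In the second, the step runs forward and free enzyme stops working, so the plateau measures the enzyme rather than the substrate. The 7 dusk readings average 42.1% target and 54.0% substrate, so the turnover budget, meaning the target made per free enzyme charged before it stops (the usual turnover number), reads 843.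

The real flask lies somewhere between these, and the dawn run tells you on which side. It gained 11% in its first 2.00 min and 13 percentage points in the next 2.00 min, a difference of 2 points that the scatter of 1.5 points on each reading does not separate from a steady gain, whereas a balance at the dusk plateau would by 24% have left 43.0% of the starting distance to cover and so be slowing. A balance may shift with temperature, so this is a leaning and not a proof, but I commit to the second extreme. My reckoning is therefore 42.1% now, with waiting, warming and taking target out all leaving that figure unchanged, while a second charge brings one more budget, 42 points, which fits within the 54.0% of substrate left, so I choose south-east.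

The forecast gave 42.1% now, north-west as best, 42% after south-west and 63% after north-west, holding that “more enzyme or more waiting gives nothing”, and on the best option it differs from my reckoning.

The flask gives 43.4% at the asked time, and south-east brings 38 points, while south-west and north-west stay at 43.4% and 43.4%.

    free enzyme → unfolded enzyme (k = 1.00 × 10⁻⁴ /s, Ea = 221 kJ/mol)
    substrate + free enzyme → target + free enzyme, rate k2*[substrate]*[free enzyme]/(1 + ([substrate]/Km2) + ([target]/Kp2)) (3.50 mM, 0.120 M, k = 1600 /M/s, Ea = 39.0 kJ/mol)
    target + free enzyme ⇌ isomer of the product + free enzyme, rate k3*[free enzyme]*[target] forward; the back reaction follows from the equilibrium constant (K = 0.430, k = 4.30 /M/s, Ea = 42.0 kJ/mol, ΔH = −73.0 kJ/mol)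
    free enzyme → spent catalyst (k = 0.00590 /s, Ea = 88.0 kJ/mol)
    (constants at 5 °C)

Taken alone, the turning of free enzyme into spent catalyst has a half-life of 2.0 min, shorter than the 54 min of the forward turning of target into isomer of the product, and half of the target-making turnover is done by 1.90 min, with 0% of the catalyst still able to turn over at 90.0 min. At 0.2 mol% of free enzyme the budget comes to 169% of the substrate charged, more than the charge, and that neighbouring flask ends with substrate at 0% and target at 91.5%.

The data were computed with made-up constants, noise included.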